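## Retrosynthetic overview
1. C1–OOH and C10=C14 come from a last-step Schenck ene reaction on the 1(10)E alkene. The C8 ester comes from Steglich coupling with an acetonide-protected acid made from (R)-solketal.
2. C6–C7 and O6–C12 are cut together, back to an acyclic (Z)-2-(bromomethyl)enoate/(Z)-enal. The ten-membered carbocycle closes first and the cis-γ-lactone follows in the same flask; no ring exists before this step.
3. C3–C4 is made by B-alkyl Suzuki coupling with a Z-β-iodoenal from but-2-yne-1,4-diol. This fixes the ring-cis C4=C5 bond and brings in the C15 acetate.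
4. C7–C8 is made by catalytic asymmetric propiolate addition, which sets C8, the only reagent-controlled core stereocentre. C11–C13 is made by trans-hydroalumination and capture with formaldehyde.
5. The E C1=C10 bond, C14 and C2–C3 come from one-pot carboalumination/vinylation of but-3-yn-1-ol.

Assumption: the SMILES is taken literally (6,7-cis lactone; C3 and C6 cis on C4=C5), germacrane numbering C1–C15 is used in the text, and (R,R)-ProPhenol is taken to deliver the alkyne to the Re face of the aldehyde (otherwise its antipode is used).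

## Route

Step 1
Reactants: 1 but-2-yne-1,4-diol
Product: 2 4-hydroxybut-2-yn-1-yl acetate
Conditions: Ac2O (0.33 equiv), pyridine, CH2Cl2/THF, 0 °C (diol in threefold excess, recovered)
Reagents that add atoms: acetic anhydride CC(=O)OC(C)=O
Why: Statistical mono-acylation of a symmetric diol used in excess (nucleophilic acyl substitution) tells the future C15–OAc from C6 at the very start; no stereocentre is involved.

Step 2
Reactants: 2 4-hydroxybut-2-yn-1-yl acetate
Product: 3 4-oxobut-2-yn-1-yl acetate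
Conditions: MnO2 (15 equiv), CH2Cl2, 23 °C
Reagents that add atoms: none
Why: MnO2 oxidation of a propargylic alcohol stops at the ynal and leaves the acetate untouched.

Step 3
Reactants: 3 4-oxobut-2-yn-1-yl acetate
Product: 4 (2Z)-2-iodo-4-oxobut-2-en-1-yl acetate
Conditions: NaI (1.1 equiv), AcOH, 23 °C
Reagents that add atoms: sodium iodide [Na+].[I-]
Why: Conjugate hydroiodination of the ynal by anti addition of H and I gives the kinetic Z-β-iodoenal, so CH2OAc (C15) is trans to CHO (C6) and the iodine marks the site cis to C6 for C3.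

Step 4
Reactants: 5 but-3-yn-1-ol; 6 vinyl bromide
Product: 8 (3E)-3-methylhexa-3,5-dien-1-ol, via E-alkenylalane 7 (not isolated)
Conditions: Me3Al (3 equiv), Cp2ZrCl2 (0.25 equiv), CH2Cl2, 0 to 23 °C; then 6, Pd(PPh3)4 (5 mol %), ZnCl2 (0.3 equiv), THF, 23 °C; aqueous work-up
Reagents that add atoms: trimethylaluminium C[Al](C)C
Why: Negishi zirconium-catalysed syn-carboalumination followed by palladium-catalysed alkenyl–alkenyl cross-coupling with retention sets the E C1=C10 bond, with C14 cis to C2.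

Step 5
Reactants: 8 (3E)-3-methylhexa-3,5-dien-1-ol
Product: 9 (3E)-3-methylhexa-3,5-dienal
Conditions: Dess–Martin periodinane, pyridine, CH2Cl2, 0 °C; used crude
Reagents that add atoms: none
Why: Dess–Martin oxidation under buffered, non-basic conditions gives the skipped dienal without moving the double bond into conjugation.

Step 6
Reactants: 9 (3E)-3-methylhexa-3,5-dienal; 10 methyl propiolate
Product: 12 methyl (4S,6E)-4-hydroxy-6-methylnona-6,8-dien-2-ynoate, via zinc alkynylide 11 (not isolated)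
Conditions: Me2Zn (3 equiv), (R,R)-ProPhenol (20 mol %), Ph3PO (40 mol %), toluene, 4 °C, slow addition of 9
Reagents that add atoms: none
Why: In this zinc–ProPhenol catalysed asymmetric alkynylation the dinuclear zinc pocket delivers the alkynyl group to the Re face of the aldehyde and sets C8 as S.

Step 7
Reactants: 12 methyl (4S,6E)-4-hydroxy-6-methylnona-6,8-dien-2-ynoate
Product: 14 methyl (2E,4S,6E)-4-hydroxy-2-(hydroxymethyl)-6-methylnona-2,6,8-trienoate, via cyclic alkenylalanate 13 (not isolated)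
Conditions: NaAlH2(OCH2CH2OMe)2 (1.1 equiv), THF, −78 °C; then monomeric CH2O (cracked paraformaldehyde), −78 to 0 °C; aq. NH4Cl
Reagents that add atoms: formaldehyde C=O
Why: Proposed new method: hydroxyl-directed trans-hydroalumination of γ-hydroxy ynoates (known to give E-γ-hydroxy enoates and, on iodination, α-iodo enoates) leaves the five-membered alanate 13 with its C11–Al bond cis to C8, and this α-(alkoxycarbonyl)vinylaluminium should add to formaldehyde with retention as in the vinylalumination of aldehydes, the closest known reaction type, so C13 ends cis to C8 and the ester trans.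

Step 8
Reactants: 14 methyl (2E,4S,6E)-4-hydroxy-2-(hydroxymethyl)-6-methylnona-2,6,8-trienoate
Product: 15 methyl (2E,4S,6E)-6-methyl-4-(triethylsilyloxy)-2-[(triethylsilyloxy)methyl]nona-2,6,8-trienoate
Conditions: Et3SiCl (2.3 equiv), imidazole, CH2Cl2, 0 °C
Reagents that add atoms: chlorotriethylsilane CC[Si](Cl)(CC)CC
Why: Double O-silylation removes both acidic protons before hydroboration and blocks cyclisation of the cis-ene-1,4-diol to a dihydrofuran; C8 is untouched.

Step 9
Reactants: 15 methyl (2E,4S,6E)-6-methyl-4-(triethylsilyloxy)-2-[(triethylsilyloxy)methyl]nona-2,6,8-trienoate; 4 (2Z)-2-iodo-4-oxobut-2-en-1-yl acetate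
Product: 17 methyl (2E,4S,6E,10E)-10-(acetoxymethyl)-6-methyl-12-oxo-4-(triethylsilyloxy)-2-[(triethylsilyloxy)methyl]dodeca-2,6,10-trienoate, via B-alkyl borane 16 (not isolated)
Conditions: 9-BBN-H (1.3 equiv), THF, 0 to 23 °C; then 4, PdCl2(dppf) (5 mol %), AsPh3 (10 mol %), Cs2CO3, DMF/H2O, 23 °C
Reagents that add atoms: none
Why: 9-BBN-H hydroborates only the terminal vinyl of the diene, and the B-alkyl Suzuki–Miyaura coupling keeps the geometry of the Z-iodide, so C3 and C6 end cis on C4=C5 (E by CIP because of CH2OAc).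

Step 10
Reactants: 17 methyl (2E,4S,6E,10E)-10-(acetoxymethyl)-6-methyl-12-oxo-4-(triethylsilyloxy)-2-[(triethylsilyloxy)methyl]dodeca-2,6,10-trienoate
Product: 18 methyl (2Z,4S,6E,10E)-10-(acetoxymethyl)-2-(bromomethyl)-6-methyl-12-oxo-4-(triethylsilyloxy)dodeca-2,6,10-trienoate
Conditions: Ph3PBr2 (1.05 equiv), CH2Cl2, −40 to −10 °C
Reagents that add atoms: dibromotriphenylphosphorane BrP(Br)(c1ccccc1)(c1ccccc1)c1ccccc1
Why: Ph3PBr2 converts silyl ethers directly into bromides (SN2 on the oxyphosphonium ion), and the unhindered primary allylic ether reacts well before the secondary C8 ether, with the alkene geometry kept.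

Step 11
Reactants: 18 methyl (2Z,4S,6E,10E)-10-(acetoxymethyl)-2-(bromomethyl)-6-methyl-12-oxo-4-(triethylsilyloxy)dodeca-2,6,10-trienoate
Product: 22 [(3aR,4S,6E,10E,11aS)-4-hydroxy-6-methyl-3-methylidene-2-oxo-2,3,3a,4,5,8,9,11a-octahydrocyclodeca[b]furan-10-yl]methyl acetate (germacrane 6S,7R,8S), via allylchromium species 19 (not isolated), via ring-closed chromium alkoxide 20 (not isolated), via triethylsilyl lactone 21 (not isolated)
Conditions: CrCl2 (10 equiv), THF/DMF 10:1, 23 °C, 18 added over 12 h (final 2 mM); aqueous work-up, crude in THF, HF·pyridine, pyridine, 0 °C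
Reagents that add atoms: none
Why: Proposed new method: two CrCl2 reduce the bromide to the 2-(methoxycarbonyl)allylchromium 19, which adds through C7 to the tethered enal in a Nozaki–Hiyama chair (closest known types: chromium-mediated ten-membered germacrane closures and intermolecular 2-(alkoxycarbonyl)allylation–lactonisation); C8, cis to CH2Cr, sits axial so C6/C7 come out syn (cis lactone), A(1,3) strain with the bulky OSiEt3 turned outward brings the aldehyde onto the C9 face (7R from 8S), and alkoxide 20 then expels methoxide, so carbocycle and lactone form in one flask before fluoride frees C8–OH.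

Step 12
Reactants: 23 [(4R)-2,2-dimethyl-1,3-dioxolan-4-yl]methanol ((R)-solketal)
Product: 24 (4S)-2,2-dimethyl-1,3-dioxolane-4-carbaldehyde
Conditions: Dess–Martin periodinane, CH2Cl2, 0 to 23 °C; used crude
Reagents that add atoms: none
Why: Dess–Martin oxidation of the primary alcohol leaves the stereocentre in place; only the descriptor changes (R to S) through CIP priorities.

Step 13
Reactants: 24 (4S)-2,2-dimethyl-1,3-dioxolane-4-carbaldehyde
Product: 25 (4R)-4-ethynyl-2,2-dimethyl-1,3-dioxolane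
Conditions: dimethyl (1-diazo-2-oxopropyl)phosphonate, K2CO3, MeOH, 0 to 23 °C
Reagents that add atoms: dimethyl (1-diazo-2-oxopropyl)phosphonate COP(=O)(OC)C(=[N+]=[N-])C(C)=O
Why: Seyferth–Gilbert homologation in the Ohira–Bestmann variant is mild enough not to epimerise the α-alkoxy aldehyde.

Step 14
Reactants: 25 (4R)-4-ethynyl-2,2-dimethyl-1,3-dioxolane
Product: 27 2-[(4R)-2,2-dimethyl-1,3-dioxolan-4-yl]prop-2-enoic acid, via internal alkenylalane 26 (not isolated)
Conditions: iBu2AlH (1.3 equiv), Ni(dppp)Cl2 (3 mol %), THF, 0 to 23 °C; then (IPr)CuCl (5 mol %), CO2 (1 atm), 23 °C; aq. citric acid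
Reagents that add atoms: carbon dioxide O=C=O
Why: Nickel-catalysed α-selective (Markovnikov) hydroalumination puts aluminium on the internal carbon, and copper–carbene catalysed carboxylation of the alkenylalane gives the 2-substituted acrylic acid without touching the stereocentre.

Step 15
Reactants: 22 hydroxy lactone (6S,7R,8S); 27 2-[(4R)-2,2-dimethyl-1,3-dioxolan-4-yl]prop-2-enoic acid
Product: 28 [(3aR,4S,6E,10E,11aS)-10-(acetoxymethyl)-6-methyl-3-methylidene-2-oxo-2,3,3a,4,5,8,9,11a-octahydrocyclodeca[b]furan-4-yl] 2-[(4R)-2,2-dimethyl-1,3-dioxolan-4-yl]prop-2-enoate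
Conditions: DCC (1.5 equiv), DMAP (0.2 equiv), CH2Cl2, 0 °C
Reagents that add atoms: none
Why: Steglich esterification acylates C8–OH with retention, and the cold, nearly neutral medium avoids translactonisation from O6 to O8.

Step 16
Reactants: 28 acetonide ester
Product: 29 [(3aR,4S,6E,10E,11aS)-10-(acetoxymethyl)-6-methyl-3-methylidene-2-oxo-2,3,3a,4,5,8,9,11a-octahydrocyclodeca[b]furan-4-yl] (3R)-3,4-dihydroxy-2-methylidenebutanoate
Conditions: AcOH/H2O 4:1, 35 °C
Reagents that add atoms: none
Why: Mild acid-catalysed acetal hydrolysis frees the diol while the esters, the allylic acetate and the 1,5-diene survive; no stereocentre is touched.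

Step 17
Reactants: 29 diol ester
Product: 30 [(3aR,4S,7R,10E,11aS)-10-(acetoxymethyl)-7-hydroperoxy-3,6-dimethylidene-2-oxo-2,3,3a,4,5,6,7,8,9,11a-decahydrocyclodeca[b]furan-4-yl] (3R)-3,4-dihydroxy-2-methylidenebutanoate (target)
Conditions: O2, tetraphenylporphyrin (1 mol %), visible light, CH2Cl2, −20 °C
Reagents that add atoms: oxygen O=O
Why: In the Schenck ene reaction singlet oxygen takes only the electron-rich C1=C10 bond (C4=C5 is deactivated by two allylic oxygens and the acrylates are inert), abstracts H from C14 on the more crowded side of the E-alkene (cis effect), and is expected to attack the outward-facing alkene face of the macrocycle to give the 1R hydroperoxide with the 10(14)-methylene; this face assignment is not verified by modelling.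

## Compound list
1 | but-2-yne-1,4-diol | OCC#CCO | starting material
2 | 4-hydroxybut-2-yn-1-yl acetate | CC(=O)OCC#CCO | intermediate
3 | 4-oxobut-2-yn-1-yl acetate | CC(=O)OCC#CC=O | intermediate
4 | (2Z)-2-iodo-4-oxobut-2-en-1-yl acetate (I cis to CHO) | CC(=O)OC/C(I)=C/C=O | intermediate
5 | but-3-yn-1-ol | C#CCCO | starting material
6 | vinyl bromide | C=CBr | starting material
7 | E-alkenylalane, [(1E)-4-(dimethylalumanyloxy)-2-methylbut-1-en-1-yl]dimethylalane | C[Al](C)/C=C(\C)CCO[Al](C)C | intermediate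
8 | (3E)-3-methylhexa-3,5-dien-1-ol | C=C/C=C(\C)CCO | intermediate
9 | (3E)-3-methylhexa-3,5-dienal | C=C/C=C(\C)CC=O | intermediate
10 | methyl propiolate | C#CC(=O)OC | starting material
11 | zinc alkynylide, methyl 3-(methylzincio)prop-2-ynoate | C[Zn]C#CC(=O)OC | intermediate
12 | methyl (4S,6E)-4-hydroxy-6-methylnona-6,8-dien-2-ynoate | C=C/C=C(\C)C[C@H](O)C#CC(=O)OC | intermediate
13 | cyclic alkenylalanate, sodium salt (five-membered O8–C8–C7=C11–Al ring, Al cis to C8) | [Na+].C=C/C=C(\C)C[C@H]1C=C(C(=O)OC)[Al-](OCCOC)(OCCOC)O1 | intermediate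
14 | methyl (2E,4S,6E)-4-hydroxy-2-(hydroxymethyl)-6-methylnona-2,6,8-trienoate | C=C/C=C(\C)C[C@H](O)/C=C(\CO)C(=O)OC | intermediate
15 | methyl (2E,4S,6E)-6-methyl-4-(triethylsilyloxy)-2-[(triethylsilyloxy)methyl]nona-2,6,8-trienoate | C=C/C=C(\C)C[C@H](O[Si](CC)(CC)CC)/C=C(\CO[Si](CC)(CC)CC)C(=O)OC | intermediate
16 | B-alkyl borane (9-BBN on C3 of 15) | B1(CC/C=C(\C)C[C@H](O[Si](CC)(CC)CC)/C=C(\CO[Si](CC)(CC)CC)C(=O)OC)C2CCCC1CCC2 | intermediate
17 | methyl (2E,4S,6E,10E)-10-(acetoxymethyl)-6-methyl-12-oxo-4-(triethylsilyloxy)-2-[(triethylsilyloxy)methyl]dodeca-2,6,10-trienoate | O=C/C=C(/COC(C)=O)CC/C=C(\C)C[C@H](O[Si](CC)(CC)CC)/C=C(\CO[Si](CC)(CC)CC)C(=O)OC | intermediate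
18 | methyl (2Z,4S,6E,10E)-10-(acetoxymethyl)-2-(bromomethyl)-6-methyl-12-oxo-4-(triethylsilyloxy)dodeca-2,6,10-trienoate | O=C/C=C(/COC(C)=O)CC/C=C(\C)C[C@H](O[Si](CC)(CC)CC)/C=C(\CBr)C(=O)OC | intermediate
19 | allylchromium species (CrCl2 on C13 of 18 in place of Br) | O=C/C=C(/COC(C)=O)CC/C=C(\C)C[C@H](O[Si](CC)(CC)CC)/C=C(\C[Cr](Cl)Cl)C(=O)OC | intermediate
20 | ring-closed chromium alkoxide (ten-membered ring, O6–CrCl2, methyl ester still open) | C=C(C(=O)OC)[C@H]1[C@@H](O[Cr](Cl)Cl)/C=C(/COC(C)=O)CC/C=C(\C)C[C@@H]1O[Si](CC)(CC)CC | intermediate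
21 | triethylsilyl lactone, [(3aS,4S,6E,10E,11aS)-6-methyl-3-methylidene-2-oxo-4-(triethylsilyloxy)-2,3,3a,4,5,8,9,11a-octahydrocyclodeca[b]furan-10-yl]methyl acetate | C=C1C(=O)O[C@H]2/C=C(/COC(C)=O)CC/C=C(\C)C[C@H](O[Si](CC)(CC)CC)[C@@H]12 | intermediate
22 | [(3aR,4S,6E,10E,11aS)-4-hydroxy-6-methyl-3-methylidene-2-oxo-2,3,3a,4,5,8,9,11a-octahydrocyclodeca[b]furan-10-yl]methyl acetate | C=C1C(=O)O[C@H]2/C=C(/COC(C)=O)CC/C=C(\C)C[C@H](O)[C@@H]12 | intermediate
23 | [(4R)-2,2-dimethyl-1,3-dioxolan-4-yl]methanol, (R)-solketal | OC[C@@H]1COC(C)(C)O1 | starting material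
24 | (4S)-2,2-dimethyl-1,3-dioxolane-4-carbaldehyde | O=C[C@@H]1COC(C)(C)O1 | intermediate
25 | (4R)-4-ethynyl-2,2-dimethyl-1,3-dioxolane | C#C[C@@H]1COC(C)(C)O1 | intermediate
26 | internal alkenylalane, {1-[(4S)-2,2-dimethyl-1,3-dioxolan-4-yl]ethenyl}bis(2-methylpropyl)alane | C=C([Al](CC(C)C)CC(C)C)[C@@H]1COC(C)(C)O1 | intermediate
27 | 2-[(4R)-2,2-dimethyl-1,3-dioxolan-4-yl]prop-2-enoic acid | C=C(C(=O)O)[C@@H]1COC(C)(C)O1 | intermediate
28 | [(3aR,4S,6E,10E,11aS)-10-(acetoxymethyl)-6-methyl-3-methylidene-2-oxo-2,3,3a,4,5,8,9,11a-octahydrocyclodeca[b]furan-4-yl] 2-[(4R)-2,2-dimethyl-1,3-dioxolan-4-yl]prop-2-enoate | C=C1C(=O)O[C@H]2/C=C(/COC(C)=O)CC/C=C(\C)C[C@H](OC(=O)C(=C)[C@@H]3COC(C)(C)O3)[C@@H]12 | intermediate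
29 | [(3aR,4S,6E,10E,11aS)-10-(acetoxymethyl)-6-methyl-3-methylidene-2-oxo-2,3,3a,4,5,8,9,11a-octahydrocyclodeca[b]furan-4-yl] (3R)-3,4-dihydroxy-2-methylidenebutanoate | C=C1C(=O)O[C@H]2/C=C(/COC(C)=O)CC/C=C(\C)C[C@H](OC(=O)C(=C)[C@@H](O)CO)[C@@H]12 | intermediate
30 | [(3aR,4S,7R,10E,11aS)-10-(acetoxymethyl)-7-hydroperoxy-3,6-dimethylidene-2-oxo-2,3,3a,4,5,6,7,8,9,11a-decahydrocyclodeca[b]furan-4-yl] (3R)-3,4-dihydroxy-2-methylidenebutanoate | C=C1C(=O)O[C@H]2/C=C(/COC(C)=O)CC[C@@H](OO)C(=C)C[C@H](OC(=O)C(=C)[C@@H](O)CO)[C@@H]12 | target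

## Step count and risks
Total step count: 17 (steps 1–3 iodoenal, 4–11 core, 12–14 side-chain acid, 15–17 end game).
Longest linear sequence: 11 steps (steps 4–11 and 15–17, from but-3-yn-1-ol).

**Step 11 (double ring closure).**
- Risks: oligomerisation, 1,4-loss of the C8 silyloxy group from 19, or the wrong C6/C7 diastereomer from a strained chair.
- Fallback: it sets out from 15 and 4 and comes back at 22.
  - Ph3PBr2 turns 15 into the diene bromide F2.
  - Indium metal in THF/H2O joins it to 4 in an intermolecular Barbier addition. C6 and C7 are then set under purely acyclic A(1,3)/chair control, giving the open syn-hydroxy ester F3 with the vinyl iodide intact.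
  - 9-BBN-H, then PdCl2(dppf)/AsPh3/Cs2CO3 at high dilution, closes C3–C4 by an intramolecular B-alkyl Suzuki coupling. The carbonate base lactonises O6 onto C12 in the same flask.
  - HF·pyridine then gives 22.

**Step 7 (alanate capture by formaldehyde).**
- Risks: protonated E-enoate only, ester reduction, or loss of geometry through an allenolate.
- Fallback: it sets out from 12 and comes back at 14.
  - The same alanate 13 is quenched with N-iodosuccinimide to give the α-iodo enoate F1.
  - The carbon is then brought in by a Stille coupling with Bu3SnCH2OH (Pd(PPh3)4, dioxane, 80 °C), which keeps the geometry.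

**Step 17 (face selectivity of the ene reaction at C1).**
- Risks: the bulky C8 ester may present the wrong alkene face or give an epimer mixture.
- Fallback: it sets out from 22 and comes back at 30.
  - The free alcohol 22 is photo-oxygenated first. Its C8–OH can hydrogen-bond the incoming oxygen and the ring carries a much smaller C8 group, giving the hydroperoxy alcohol F4.
  - The more acidic OOH is capped with one equivalent of Et3SiCl/imidazole to give the silyl peroxide F5.
  - C8–OH is esterified with 27 (DCC, DMAP) to give the protected ester F6.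
  - Aqueous acetic acid removes the acetonide and the peroxide silyl group together.

## Further compounds
F1 | step 7 | methyl (2Z,4S,6E)-4-hydroxy-2-iodo-6-methylnona-2,6,8-trienoate | C=C/C=C(\C)C[C@H](O)/C=C(\I)C(=O)OC
F2 | step 11 | methyl (2Z,4S,6E)-2-(bromomethyl)-6-methyl-4-(triethylsilyloxy)nona-2,6,8-trienoate | C=C/C=C(\C)C[C@H](O[Si](CC)(CC)CC)/C=C(\CBr)C(=O)OC
F3 | step 11 | methyl (3S,4R,5Z)-7-acetoxy-4-hydroxy-6-iodo-2-methylidene-3-[(1S,3E)-3-methyl-1-(triethylsilyloxy)hexa-3,5-dien-1-yl]hept-5-enoate | C=C(C(=O)OC)[C@@H]([C@@H](O)/C=C(I)/COC(C)=O)[C@H](C/C(C)=C/C=C)O[Si](CC)(CC)CC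
F4 | step 17 | [(3aR,4S,7R,10E,11aS)-7-hydroperoxy-4-hydroxy-3,6-dimethylidene-2-oxo-2,3,3a,4,5,6,7,8,9,11a-decahydrocyclodeca[b]furan-10-yl]methyl acetate | C=C1C(=O)O[C@H]2/C=C(/COC(C)=O)CC[C@@H](OO)C(=C)C[C@H](O)[C@@H]12
F5 | step 17 | [(3aR,4S,7R,10E,11aS)-4-hydroxy-3,6-dimethylidene-2-oxo-7-(triethylsilylperoxy)-2,3,3a,4,5,6,7,8,9,11a-decahydrocyclodeca[b]furan-10-yl]methyl acetate | C=C1C(=O)O[C@H]2/C=C(/COC(C)=O)CC[C@@H](OO[Si](CC)(CC)CC)C(=C)C[C@H](O)[C@@H]12
F6 | step 17 | [(3aR,4S,7R,10E,11aS)-10-(acetoxymethyl)-3,6-dimethylidene-2-oxo-7-(triethylsilylperoxy)-2,3,3a,4,5,6,7,8,9,11a-decahydrocyclodeca[b]furan-4-yl] 2-[(4R)-2,2-dimethyl-1,3-dioxolan-4-yl]prop-2-enoate | C=C1C(=O)O[C@H]2/C=C(/COC(C)=O)CC[C@@H](OO[Si](CC)(CC)CC)C(=C)C[C@H](OC(=O)C(=C)[C@@H]3COC(C)(C)O3)[C@@H]12
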